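**Retrosynthetic overview**

1. Artoflavanone 13 ⇐ its 5-O-TIPS ether 12 by desilylation; rings A and B are bought, and only the pyranone ring C is built, last.
2. Ring C is opened at C2–C3: 12 ⇐ achiral diazoketone 11, where C3 is the diazo carbon of the aryl ketone and C2 is the CH2 of a 3,4,5-trimethoxybenzyl ether on O1. An enantioselective Rh(II) carbenoid insertion into one of the two enantiotopic C2–H bonds closes ring C and sets C2.
3. Enabling feature: C2 is both benzylic to ring B and bonded to the ring oxygen O1, so its C–H bonds are doubly activated. The O1–C8a–C4a–C4 aryl ketone unit of ring A holds C2 in a 1,6-relation to C3, and the 1,5-position is O1 itself, which has no C–H.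
4. 11 ⇐ methyl ketone 7 (diazo transfer) ⇐ 5 (silylation of the chelated OH) ⇐ 3 + benzyl chloride 4 (O-alkylation of the less hindered OH) ⇐ acetophenone 1 + prenyl bromide 2 (nuclear prenylation).

Key step: step 5

Assumption: the sense of induction of the prolinate catalyst on this substrate cannot be assigned in advance. The catalyst antipode that leads to the (2S) product is identified from the first run, and the enantiomeric purity of 12 is raised by crystallisation if needed.

**Step 1**
Reactants: 1 1-(2,6-dihydroxy-4-methoxyphenyl)ethan-1-one; 2 prenyl bromide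
Product: 3 1-[2,6-dihydroxy-4-methoxy-3-(3-methylbut-2-en-1-yl)phenyl]ethan-1-one (acronylin)
Conditions: prenyl bromide (1.0 equiv), 10% aq. KOH, 0 °C to rt
Reagents that add atoms: prenyl bromide, CC(C)=CCBr
Why: Nuclear (C-)prenylation of the phloroacetophenone-type phenoxide, whose oxygen is solvated in water so that the soft allylic bromide is taken up at ring carbon; C3 and C5 of 1 are equivalent, so mono-C-alkylation should give a single isomer.

**Step 2**
Reactants: 3; 4 5-(chloromethyl)-1,2,3-trimethoxybenzene (3,4,5-trimethoxybenzyl chloride)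
Product: 5 1-[2-hydroxy-4-methoxy-3-(3-methylbut-2-en-1-yl)-6-[(3,4,5-trimethoxyphenyl)methoxy]phenyl]ethan-1-one
Conditions: 4 (1.05 equiv), K2CO3, KI (cat.), acetone, reflux
Reagents that add atoms: 3,4,5-trimethoxybenzyl chloride, COc1cc(CCl)cc(OC)c1OC
Why: Williamson ether synthesis in which the 6-OH, flanked only by H, should be alkylated in preference to the 2-OH, which is flanked by the prenyl group and kept in the hydrogen bond to the carbonyl.

**Step 3**
Reactants: 5; 6 triisopropylsilyl trifluoromethanesulfonate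
Product: 7 1-[4-methoxy-3-(3-methylbut-2-en-1-yl)-6-[(3,4,5-trimethoxyphenyl)methoxy]-2-[tri(propan-2-yl)silyloxy]phenyl]ethan-1-one
Conditions: TIPSOTf (1.2 equiv), 2,6-lutidine, CH2Cl2, 0 °C to rt
Reagents that add atoms: triisopropylsilyl triflate, CC(C)[Si](C(C)C)(C(C)C)OS(=O)(=O)C(F)(F)F
Why: O-silylation with a silyl triflate, which is electrophilic enough for the hindered chelated phenol, while the weak base and the small excess should leave the methyl ketone un-enolised; the TIPS ether removes the O–H that a carbenoid would otherwise take.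

**Step 4**
Reactants: 7; 8 2,2,2-trifluoroethyl trifluoroacetate; 9 4-acetamidobenzenesulfonyl azide
Product: 11 2-diazo-1-[4-methoxy-3-(3-methylbut-2-en-1-yl)-6-[(3,4,5-trimethoxyphenyl)methoxy]-2-[tri(propan-2-yl)silyloxy]phenyl]ethan-1-one, via trifluoroacetyl ketone 10 (not isolated)
Conditions: LiHMDS, THF, −78 °C; then CF3CO2CH2CF3, −78 °C; 5% aq. HCl work-up; then p-ABSA, Et3N, H2O (1 equiv), MeCN, rt
Reagents that add atoms: 4-acetamidobenzenesulfonyl azide, CC(=O)Nc1ccc(cc1)S(=O)(=O)N=[N+]=[N-] (gives the N2 unit of 11); 2,2,2-trifluoroethyl trifluoroacetate, FC(F)(F)COC(=O)C(F)(F)F (its CF3CO group is carried only in 10)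
Why: Detrifluoroacetylative diazo transfer, in which the kinetic lithium enolate is C-trifluoroacetylated and the resulting 1,3-diketone undergoes Regitz diazo transfer with loss of the trifluoroacetyl group as the N-sulfonyl trifluoroacetamide.

**Step 5**
Reactants: 11
Product: 12 (2S)-7-methoxy-6-(3-methylbut-2-en-1-yl)-2-(3,4,5-trimethoxyphenyl)-5-[tri(propan-2-yl)silyloxy]-2,3-dihydro-4H-chromen-4-one
Conditions: Rh2(DOSP)4 (1 mol %, enantiomer chosen to give (2S)-12), CH2Cl2/hexane, 0 °C to rt, slow addition of 11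
Reagents that add atoms: none
Why: Rh(II) expels N2 from 11 to give an electrophilic Rh carbenoid at C3, which inserts into one benzylic C2–H bond of the ArCH2–O ether through a concerted, asynchronous three-centre transition state with hydride-like transfer from C2, so that the C2–C3 and C3–H bonds form in one event and the catalyst is released. The closest known reaction type is the Rh(II)-carboxylate-catalysed asymmetric intramolecular C–H insertion of 2-alkoxyaryl diazo ketones to 2-substituted chroman-4-ones. The pyranone ring closes as a six-membered 1,6-C–H insertion; the usual 1,5-mode is not available because the 1,5-atom is the ether oxygen O1, which carries no hydrogen. The only new stereocentre, C2, comes from the choice between the two enantiotopic benzylic hydrogens and is controlled solely by the chiral N-arylsulfonylprolinate ligand sphere (catalyst control, no stereocentre in the substrate). The step needs chemoselectivity for C–H insertion over attack of the carbenoid on the lone pair of O1 (oxonium ylide, then benzyl shift to a benzofuran-3-one): the C2–H bonds are activated twice (α to oxygen, benzylic to an electron-rich ring), carboxylate-ligated Rh(II) favours insertion over ylide chemistry in this scaffold, and slow addition keeps carbenoid dimerisation down. The second ortho oxygen is masked as a TIPS ether with a shielded lone pair and no C–H within reach of a six-ring insertion, and the prenyl alkene sits meta to the acyl group and cannot reach C3.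

**Step 6**
Reactants: 12
Product: 13 artoflavanone, (2S)-5-hydroxy-7-methoxy-6-(3-methylbut-2-en-1-yl)-2-(3,4,5-trimethoxyphenyl)-2,3-dihydro-4H-chromen-4-one
Conditions: TBAF (1.1 equiv), AcOH (1.1 equiv), THF, 0 °C
Reagents that add atoms: none
Why: Fluoride cleavage of the aryl silyl ether in an acetic acid-buffered medium, which should avoid both base-induced ring opening to the chalcone (the path that would racemise C2) and acid-induced cyclisation of the prenyl group onto the freed 5-OH.

**Compound list**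

1 | 1-(2,6-dihydroxy-4-methoxyphenyl)ethan-1-one | CC(=O)c1c(O)cc(OC)cc1O | starting material
2 | prenyl bromide (1-bromo-3-methylbut-2-ene) | CC(C)=CCBr | starting material
3 | 1-[2,6-dihydroxy-4-methoxy-3-(3-methylbut-2-en-1-yl)phenyl]ethan-1-one | CC(=O)c1c(O)cc(OC)c(CC=C(C)C)c1O | intermediate
4 | 5-(chloromethyl)-1,2,3-trimethoxybenzene | COc1cc(CCl)cc(OC)c1OC | starting material
5 | 1-[2-hydroxy-4-methoxy-3-(3-methylbut-2-en-1-yl)-6-[(3,4,5-trimethoxyphenyl)methoxy]phenyl]ethan-1-one | CC(=O)c1c(OCc2cc(OC)c(OC)c(OC)c2)cc(OC)c(CC=C(C)C)c1O | intermediate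
6 | triisopropylsilyl trifluoromethanesulfonate | CC(C)[Si](C(C)C)(C(C)C)OS(=O)(=O)C(F)(F)F | starting material
7 | 1-[4-methoxy-3-(3-methylbut-2-en-1-yl)-6-[(3,4,5-trimethoxyphenyl)methoxy]-2-[tri(propan-2-yl)silyloxy]phenyl]ethan-1-one | CC(=O)c1c(OCc2cc(OC)c(OC)c(OC)c2)cc(OC)c(CC=C(C)C)c1O[Si](C(C)C)(C(C)C)C(C)C | intermediate
8 | 2,2,2-trifluoroethyl trifluoroacetate | FC(F)(F)COC(=O)C(F)(F)F | starting material
9 | 4-acetamidobenzenesulfonyl azide | CC(=O)Nc1ccc(cc1)S(=O)(=O)N=[N+]=[N-] | starting material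
10 | 4,4,4-trifluoro-1-[4-methoxy-3-(3-methylbut-2-en-1-yl)-6-[(3,4,5-trimethoxyphenyl)methoxy]-2-[tri(propan-2-yl)silyloxy]phenyl]butane-1,3-dione | O=C(CC(=O)C(F)(F)F)c1c(OCc2cc(OC)c(OC)c(OC)c2)cc(OC)c(CC=C(C)C)c1O[Si](C(C)C)(C(C)C)C(C)C | intermediate
11 | 2-diazo-1-[4-methoxy-3-(3-methylbut-2-en-1-yl)-6-[(3,4,5-trimethoxyphenyl)methoxy]-2-[tri(propan-2-yl)silyloxy]phenyl]ethan-1-one | [N-]=[N+]=CC(=O)c1c(OCc2cc(OC)c(OC)c(OC)c2)cc(OC)c(CC=C(C)C)c1O[Si](C(C)C)(C(C)C)C(C)C | intermediate
12 | (2S)-7-methoxy-6-(3-methylbut-2-en-1-yl)-2-(3,4,5-trimethoxyphenyl)-5-[tri(propan-2-yl)silyloxy]-2,3-dihydro-4H-chromen-4-one | COc1cc2c(c(O[Si](C(C)C)(C(C)C)C(C)C)c1CC=C(C)C)C(=O)C[C@@H](c1cc(OC)c(OC)c(OC)c1)O2 | intermediate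
13 | artoflavanone, (2S)-5-hydroxy-7-methoxy-6-(3-methylbut-2-en-1-yl)-2-(3,4,5-trimethoxyphenyl)-2,3-dihydro-4H-chromen-4-one | COc1cc2c(c(O)c1CC=C(C)C)C(=O)C[C@@H](c1cc(OC)c(OC)c(OC)c1)O2 | target

**Step count and risks**

Total step count: 6. Longest linear sequence: 6 steps (1 → 13).

Steps most likely to fail:

1. Step 5 (key step). The carbenoid may be captured by the lone pair of the ether oxygen and pass through an oxonium ylide with migration of the benzyl group faster than it inserts into the C–H bond, or the two enantiotopic hydrogens may be told apart too weakly. The fallback gives up carbenoid chemistry and sets out from 3.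
   - Allyl bromide and K2CO3 in acetone should alkylate the less hindered phenol to give 1-[2-hydroxy-4-methoxy-3-(3-methylbut-2-en-1-yl)-6-(prop-2-en-1-yloxy)phenyl]ethan-1-one F1.
   - MOMCl and NaH in DMF should cap the hindered phenol as 1-[4-methoxy-2-(methoxymethoxy)-3-(3-methylbut-2-en-1-yl)-6-(prop-2-en-1-yloxy)phenyl]ethan-1-one F2.
   - Pd(PPh3)4 and morpholine in THF should remove the allyl group to give 1-[6-hydroxy-4-methoxy-2-(methoxymethoxy)-3-(3-methylbut-2-en-1-yl)phenyl]ethan-1-one F3.
   - Claisen–Schmidt condensation with 3,4,5-trimethoxybenzaldehyde (KOH, EtOH) should give (E)-1-[6-hydroxy-4-methoxy-2-(methoxymethoxy)-3-(3-methylbut-2-en-1-yl)phenyl]-3-(3,4,5-trimethoxyphenyl)prop-2-en-1-one F4.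
   - Oxa-Michael cyclisation through the only free phenol (NaOAc, EtOH, reflux) should give racemic 7-methoxy-5-(methoxymethoxy)-6-(3-methylbut-2-en-1-yl)-2-(3,4,5-trimethoxyphenyl)-2,3-dihydro-4H-chromen-4-one F5.
   - Kinetic resolution by asymmetric transfer hydrogenation ([Cp*RhCl(TsDPEN)], HCO2H/Et3N, EtOAc, rt, using the TsDPEN antipode that reduces the (2R)-ketone faster) should leave (2S)-7-methoxy-5-(methoxymethoxy)-6-(3-methylbut-2-en-1-yl)-2-(3,4,5-trimethoxyphenyl)-2,3-dihydro-4H-chromen-4-one F6. It is separated from the cis alcohol (2R,4R)-7-methoxy-5-(methoxymethoxy)-6-(3-methylbut-2-en-1-yl)-2-(3,4,5-trimethoxyphenyl)-3,4-dihydro-2H-chromen-4-ol F7.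
   - HCl in MeOH at 40 °C should remove the MOM group from F6, and the fallback comes back to the route at 13.

2. Step 4. The TIPS group may migrate from the phenolic oxygen to the enolate oxygen under LiHMDS, or the doubly ortho-substituted ketone may be trifluoroacetylated incompletely. The fallback avoids strong base and sets out from 7. Heating with N,N-dimethylformamide dimethyl acetal (toluene, 105 °C) should give the enaminone (E)-3-(dimethylamino)-1-[4-methoxy-3-(3-methylbut-2-en-1-yl)-6-[(3,4,5-trimethoxyphenyl)methoxy]-2-[tri(propan-2-yl)silyloxy]phenyl]prop-2-en-1-one F8. Diazo transfer to the enaminone with 4-acetamidobenzenesulfonyl azide (dioxane, rt; cycloaddition and loss of the N-sulfonyl formamidine) should give the diazoketone, and the fallback comes back to the route at 11.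

3. Step 1. O-alkylation and double alkylation of the ambident phenoxide may outrun mono-C-alkylation. The fallback moves the carbon substituent in by a sigmatropic shift and sets out from 1. Allyl bromide (1 equiv) and K2CO3 in acetone should give 1-[2-hydroxy-4-methoxy-6-(prop-2-en-1-yloxy)phenyl]ethan-1-one F9. Aromatic Claisen rearrangement (N,N-diethylaniline, 195 °C) can only deliver the allyl group to the free ortho carbon, giving 1-[2,6-dihydroxy-4-methoxy-3-(prop-2-en-1-yl)phenyl]ethan-1-one F10. Cross-metathesis with 2-methylbut-2-ene (Grubbs second-generation catalyst, CH2Cl2, 40 °C) should turn the allyl into the prenyl group, and the fallback comes back to the route at 3.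

**Further compounds**

F1 | step 5 | 1-[2-hydroxy-4-methoxy-3-(3-methylbut-2-en-1-yl)-6-(prop-2-en-1-yloxy)phenyl]ethan-1-one | CC(=O)c1c(OCC=C)cc(OC)c(CC=C(C)C)c1O
F2 | step 5 | 1-[4-methoxy-2-(methoxymethoxy)-3-(3-methylbut-2-en-1-yl)-6-(prop-2-en-1-yloxy)phenyl]ethan-1-one | CC(=O)c1c(OCC=C)cc(OC)c(CC=C(C)C)c1OCOC
F3 | step 5 | 1-[6-hydroxy-4-methoxy-2-(methoxymethoxy)-3-(3-methylbut-2-en-1-yl)phenyl]ethan-1-one | CC(=O)c1c(O)cc(OC)c(CC=C(C)C)c1OCOC
F4 | step 5 | (E)-1-[6-hydroxy-4-methoxy-2-(methoxymethoxy)-3-(3-methylbut-2-en-1-yl)phenyl]-3-(3,4,5-trimethoxyphenyl)prop-2-en-1-one | COCOc1c(CC=C(C)C)c(OC)cc(O)c1C(=O)/C=C/c1cc(OC)c(OC)c(OC)c1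
F5 | step 5 | racemic 7-methoxy-5-(methoxymethoxy)-6-(3-methylbut-2-en-1-yl)-2-(3,4,5-trimethoxyphenyl)-2,3-dihydro-4H-chromen-4-one | COCOc1c(CC=C(C)C)c(OC)cc2OC(c3cc(OC)c(OC)c(OC)c3)CC(=O)c12
F6 | step 5 | (2S)-7-methoxy-5-(methoxymethoxy)-6-(3-methylbut-2-en-1-yl)-2-(3,4,5-trimethoxyphenyl)-2,3-dihydro-4H-chromen-4-one | COCOc1c(CC=C(C)C)c(OC)cc2O[C@H](c3cc(OC)c(OC)c(OC)c3)CC(=O)c12
F7 | step 5 | (2R,4R)-7-methoxy-5-(methoxymethoxy)-6-(3-methylbut-2-en-1-yl)-2-(3,4,5-trimethoxyphenyl)-3,4-dihydro-2H-chromen-4-ol | COCOc1c(CC=C(C)C)c(OC)cc2O[C@@H](c3cc(OC)c(OC)c(OC)c3)C[C@@H](O)c12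
F8 | step 4 | (E)-3-(dimethylamino)-1-[4-methoxy-3-(3-methylbut-2-en-1-yl)-6-[(3,4,5-trimethoxyphenyl)methoxy]-2-[tri(propan-2-yl)silyloxy]phenyl]prop-2-en-1-one | CN(C)/C=C/C(=O)c1c(OCc2cc(OC)c(OC)c(OC)c2)cc(OC)c(CC=C(C)C)c1O[Si](C(C)C)(C(C)C)C(C)C
F9 | step 1 | 1-[2-hydroxy-4-methoxy-6-(prop-2-en-1-yloxy)phenyl]ethan-1-one | CC(=O)c1c(O)cc(OC)cc1OCC=C
F10 | step 1 | 1-[2,6-dihydroxy-4-methoxy-3-(prop-2-en-1-yl)phenyl]ethan-1-one | CC(=O)c1c(O)cc(OC)c(CC=C)c1O
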